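**Plan**
Labels: ring A is the cyclopentane, ring B the bromocyclohexane fused to it, ring C the γ-lactone bridging ring B, and ring D the bromo-gem-dimethylcyclohexyl acetate. Retrosynthetic cuts, in order: acetate C–O; the bond from the linker CH2 to the ring D carbinol carbon; the exocyclic carbon of ring A (back to a ketone); the lactone O–C(CH3) bond; C–Br of ring B (back to C–B on the other face); finally both ring B bonds, C(quaternary)–CH(B) and CH(ring fusion)–CH(CH3).
Enabling feature: ring B carries four adjacent stereocentres, CHBr, the quaternary carbon, the ring-fusion CH and the C(CH3)(O) carbon, on a cis-hydrindane. Br and CH3 lie on opposite faces. An E,E-diene can only deliver its two end groups cis, so the bromine site travels as boron and is inverted afterwards.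
Forward order: ring A is bought as a cyclopentenone, ring B closes by cycloaddition, and ring C by C–H lactonisation. Ring D is made separately from 6-methylhept-5-en-2-one by a cationic ring closure and is joined last.
Stereochemistry: the chiral Lewis acid, the endo rule and the diene geometry set the four ring B centres. C–B to C–Br goes with inversion and C–H to C–O with retention. Convex-face hydroboration sets the ring A CH. Shi epoxidation followed by SN2 opening sets the ring D CHBr, and equatorial addition to the ring D ketone sets the carbinol carbon.

Key step: step 3

Assumption: the sense of induction in step 3 is assigned from the α-C–H···O/π-stacking binding model for s-trans cyclic enones, which calls for the (R)-diphenylprolinol-derived catalyst; the (S)-antipode is equally available if the sense proves opposite.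

Step 1
Reactants: 1 3-oxocyclopent-1-ene-1-carboxylic acid
Product: 2 tert-butyl 3-oxocyclopent-1-ene-1-carboxylate
Conditions: isobutene (excess), H2SO4 (cat.), CH2Cl2, sealed vessel, rt
Reagents that add atoms: 2-methylpropene (isobutene), CC(C)=C
Why: Acid-catalysed addition of the carboxylic acid to isobutene (tert-butyl esterification) is routine, and this ester is chosen because it shields the ester carbonyl from Lewis acid and aryllithium and later leaves under the same acid that opens the ketal.

Step 2
Reactants: 3 (E)-but-2-enal (crotonaldehyde); 4 (dichloromethyl)boronic acid pinacol ester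
Product: 5 (1E,3E)-penta-1,3-dien-1-ylboronic acid pinacol ester
Conditions: CrCl2 (8 equiv), LiI (4 equiv), THF, 25 °C
Reagents that add atoms: none
Why: The chromium-mediated Takai–Utimoto olefination of aldehydes with the dichloromethylboronate is known to give E-alkenylboronates, and the E alkene of 3 is carried through unchanged.

Step 3
Reactants: 2 tert-butyl 3-oxocyclopent-1-ene-1-carboxylate; 5 (1E,3E)-penta-1,3-dien-1-ylboronic acid pinacol ester
Product: 6 tert-butyl (3aR,4S,7R,7aR)-7-methyl-1-oxo-4-(pinacolboryl)-1,2,3,4,7,7a-hexahydro-3aH-indene-3a-carboxylate (cis-hydrindenone; Bpin, CH3 and ring A on one face of ring B, ester and H-7a on the other)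
Conditions: (R)-3,3-diphenyl-1-(2-methylphenyl)tetrahydro-1H,3H-pyrrolo[1,2-c][1,3,2]oxazaborole (20 mol%), HNTf2 (18 mol%), CH2Cl2, −40 to −20 °C; Et3N quench
Reagents that add atoms: none
Why: The cationic oxazaborolidine binds the ring ketone of 2 at the lone pair next to the alkene, and 5 adds in a concerted but asynchronous [4+2] cycloaddition in which the bond from the boron-bearing diene terminus to the ester-bearing β-carbon runs ahead of the bond from the methyl-bearing terminus to the α-carbon. The closest known reaction types are oxazaborolidinium-catalysed Diels–Alder additions to cyclic enones and thermal or Lewis acid-promoted cycloadditions of 1-boryl dienes. Ring B closes as the six-membered cycloadduct ring, both σ-bonds forming suprafacially on the cyclopentene, so rings A and B are cis-fused with ester and ring-fusion H on the same side. The quaternary carbon and the ring-fusion CH follow from the enone face left open by the catalyst (diene on the Re face of the α-carbon), while the boryl and methyl carbons follow from the E,E geometry of 5 combined with the endo placement of the ketone-bearing ring A, which brings both outer diene substituents onto the ring A face. Regioselectivity requires the ketone and not the ester to polarise the alkene, which is secured because the ketone is the stronger Lewis base, the tert-butyl group hinders the ester carbonyl, and methyl is a stronger director on the diene than the pinacol boronate. Endo selectivity rests on secondary overlap with the activated ketone and on the bulky ester preferring the exo position.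

Step 4
Reactants: 6 cis-hydrindenone allylboronate
Product: 7 tert-butyl (3aR,4S,7R,7aR)-7-methyl-1-oxo-4-(pinacolboryl)octahydro-3aH-indene-3a-carboxylate
Conditions: H2 (1 atm), Rh/Al2O3 (5 wt%), EtOAc, rt
Reagents that add atoms: none
Why: Heterogeneous hydrogenation of the cis-disubstituted ring alkene creates no stereocentre and removes the allylboronate reactivity, and rhodium is preferred to palladium to suppress double-bond migration into the two allylic stereocentres.

Step 5
Reactants: 7 saturated keto boronate
Product: 8 ethylene ketal of 7 (spiro-dioxolane at the ring A carbonyl carbon, all stereocentres as in 7)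
Conditions: Me3SiOCH2CH2OSiMe3, Me3SiOTf (5 mol%), CH2Cl2, −78 to −20 °C
Reagents that add atoms: 1,2-bis(trimethylsilyloxy)ethane, C[Si](C)(C)OCCO[Si](C)(C)C
Why: Noyori ketalisation under aprotic low-temperature conditions masks the ketone against the aryllithium of the next step without cleaving the tert-butyl ester or enolising the ring-fusion CH.

Step 6
Reactants: 8 ketal boronate
Product: 10 bromo ketal ester (Br on the ester face of ring B and anti to ring A), via lithium aryl boronate complex 9 (not isolated)
Conditions: 3,5-(CF3)2C6H3Br, n-BuLi, THF, −78 °C; add 8; then NBS, THF, −78 °C to rt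
Reagents that add atoms: N-bromosuccinimide, O=C1CCC(=O)N1Br
Why: Stereoinvertive electrophilic bromodeboronation of a secondary boronate complex (SE2 with inversion), in which the electron-poor aryl group turns the ate complex into a carbon nucleophile that meets NBS at the lobe opposite boron, so bromine arrives on the face of the ester.

Step 7
Reactants: 10 bromo ketal ester
Product: 11 (3aR,4R,7R,7aR)-4-bromo-7-methyl-1-oxooctahydro-3aH-indene-3a-carboxylic acid
Conditions: CF3CO2H–CH2Cl2–H2O (10:10:1), 0 °C to rt
Reagents that add atoms: water, O
Why: Acidolysis removes both acid-labile groups in one operation (E1 loss of isobutene from the ester and hydrolysis of the dioxolane) and avoids base, which could eliminate HBr.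

Step 8
Reactants: 11 bromo keto acid
Product: 12 tricyclic keto lactone (ring C joins the angular carboxyl to the CH3-bearing carbon on the face opposite ring A; Br equatorial on the lactone face)
Conditions: (S,S)-Mn(pdp)(OTf)2 (2 mol%), H2O2 (50% aq, 2 equiv, slow addition), MeCN, 0 °C
Reagents that add atoms: none
Why: In this carboxylate-directed γ-C–H lactonisation with a bioinspired manganese catalyst, the bound acid holds the metal-oxo next to the only tertiary C–H that is 1,3-diaxial to it and remote from ketone and bromide, and hydrogen abstraction with fast carboxylate rebound closes ring C with retention at the methyl-bearing carbon.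

Step 9
Reactants: 12 tricyclic keto lactone
Product: 13 exocyclic methylene lactone (C=CH2 in place of the ring A ketone)
Conditions: Zn, CH2Br2, TiCl4 (reagent pre-formed in THF, −40 to 5 °C); then 12, CH2Cl2, 0 °C to rt
Reagents that add atoms: dibromomethane, BrCBr
Why: Lombardo methylenation is non-basic and selective for ketones over lactones, which matters because 12 is a β-acyloxy ketone that a Wittig ylide could open by E1cB elimination or epimerise at the ring fusion.

Step 10
Reactants: 13 exocyclic methylene lactone
Product: 15 primary iodide (CH2I on the concave face of ring A and cis to the CH3-bearing carbon), via B-alkyl-9-BBN adduct 14 (not isolated)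
Conditions: 9-BBN, THF, rt; then I2, NaOMe/MeOH, 0 °C
Reagents that add atoms: iodine, [I][I]
Why: In this hydroboration followed by base-induced iodinolysis of the primary carbon–boron bond, 9-BBN can reach the alkene only from the convex face of ring A (the side of the ring-fusion H), so hydrogen is delivered there and the CH2 group is pushed to the concave face as the target requires.

Step 11
Reactants: 16 6-methylhept-5-en-2-one
Product: 17 4-[(2S)-3,3-dimethyloxiran-2-yl]butan-2-one
Conditions: 1,2:4,5-di-O-isopropylidene-β-L-erythro-2,3-hexodiulo-2,6-pyranose (30 mol%), KHSO5 (as 2KHSO5·KHSO4·K2SO4), K2CO3, Bu4NHSO4, MeCN–CH2(OMe)2 / aq. Na2B4O7–Na2EDTA buffer, 0 °C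
Reagents that add atoms: potassium peroxymonosulfate, [K+].[O-]S(=O)(=O)OO
Why: In this Shi epoxidation of a trisubstituted alkene, the chiral dioxirane from the L-fructose-derived ketone reacts through the spiro transition state on the face that gives the S epoxide (the D-series gives R), and the methyl ketone of 16 is too poor a dioxirane precursor to compete.

Step 12
Reactants: 17 (S)-epoxy ketone
Product: 18 (5R)-5-bromo-6-hydroxy-6-methylheptan-2-one
Conditions: Li2NiBr4, THF, 0 °C to rt; aq. phosphate buffer
Reagents that add atoms: dilithium tetrabromonickelate Li2NiBr4, [Li+].[Li+].[Ni+2].[Br-].[Br-].[Br-].[Br-]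
Why: Soft bromide from Li2NiBr4 opens the epoxide by SN2 attack at the less substituted carbon, so the C–Br stereocentre forms with inversion and the tertiary carbon keeps the oxygen.

Step 13
Reactants: 18 bromohydrin
Product: 19 (5R)-5-bromo-6-chloro-6-methylheptan-2-one
Conditions: conc. aq. HCl, ZnCl2, 0 °C to rt
Reagents that add atoms: hydrogen chloride, Cl
Why: Lucas-type SN1 substitution of the tertiary alcohol, assisted by the neighbouring bromine (a bromiranium ion opened by chloride at its tertiary carbon), leaves the CHBr centre untouched and installs a leaving group that survives the strong base of the next step.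

Step 14
Reactants: 19 bromo chloro ketone
Product: 20 {[(5R)-5-bromo-6-chloro-6-methylhept-1-en-2-yl]oxy}trimethylsilane
Conditions: LiN(i-Pr)2, Me3SiCl (in situ), THF, −78 °C
Reagents that add atoms: chlorotrimethylsilane, C[Si](C)(C)Cl
Why: Kinetic deprotonation of the methyl ketone at its CH3 group with in situ silylation gives the terminal silyl enol ether, because ketone deprotonation at −78 °C is far faster than E2 attack on the halides.

Step 15
Reactants: 20 terminal silyl enol ether
Product: 21 (4R)-4-bromo-3,3-dimethylcyclohexan-1-one
Conditions: TiCl4 (1.1 equiv), CH2Cl2, −78 to −40 °C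
Reagents that add atoms: none
Why: In this intramolecular Reetz α-tert-alkylation, TiCl4 ionises the tertiary chloride to the bromine-bridged cation, the enol ether carbon attacks its tertiary terminus in a chair-like six-membered closure that forms ring D, and the CHBr centre, whose bonds are never broken, keeps its configuration.

Step 16
Reactants: 15 primary iodide; 21 (4R)-4-bromo-3,3-dimethylcyclohexan-1-one
Product: 23 tertiary alcohol (ring D 1R,4R; OH cis to Br), via alkylsamarium diiodide 22 (not isolated)
Conditions: SmI2 (2.5 equiv), NiI2 (2 mol%), THF, 0 °C, 15 premixed with 21 (2 equiv); aq. NH4Cl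
Reagents that add atoms: none
Why: In this samarium Barbier reaction, SmI2 reduces the primary iodide much faster than the hindered secondary bromides or the lactone, and the alkylsamarium adds to 21 from the equatorial side, away from the axial 3-methyl group of the chair with equatorial bromine, so the new C–C bond is equatorial and the oxygen axial, cis to bromine.

Step 17
Reactants: 23 tertiary alcohol
Product: 24 CNP0133010.1 (target acetate)
Conditions: Ac2O, DMAP, Et3N, CH2Cl2, 40 °C
Reagents that add atoms: acetic anhydride, CC(=O)OC(C)=O
Why: DMAP-catalysed acylation of the hindered tertiary alcohol with acetic anhydride forms the acetate without touching any stereocentre.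

**Compound list**
1 | 3-oxocyclopent-1-ene-1-carboxylic acid | O=C1CCC(C(=O)O)=C1 | starting material
2 | tert-butyl 3-oxocyclopent-1-ene-1-carboxylate | O=C1CCC(C(=O)OC(C)(C)C)=C1 | intermediate
3 | (E)-but-2-enal | C/C=C/C=O | starting material
4 | (dichloromethyl)boronic acid pinacol ester | ClC(Cl)B1OC(C)(C)C(C)(C)O1 | starting material
5 | (1E,3E)-penta-1,3-dien-1-ylboronic acid pinacol ester | C/C=C/C=C/B1OC(C)(C)C(C)(C)O1 | intermediate
6 | (3aR,4S,7R,7aR) cis-hydrindenone allylboronate tert-butyl ester (endo adduct) | O=C1CC[C@@]2(C(=O)OC(C)(C)C)[C@@H](B3OC(C)(C)C(C)(C)O3)C=C[C@@H](C)[C@@H]12 | intermediate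
7 | (3aR,4S,7R,7aR) saturated keto boronate tert-butyl ester | O=C1CC[C@@]2(C(=O)OC(C)(C)C)[C@@H](B3OC(C)(C)C(C)(C)O3)CC[C@@H](C)[C@@H]12 | intermediate
8 | ethylene ketal of 7 | C12(OCCO1)CC[C@@]3(C(=O)OC(C)(C)C)[C@@H](B4OC(C)(C)C(C)(C)O4)CC[C@@H](C)[C@@H]23 | intermediate
9 | lithium [3,5-bis(trifluoromethyl)phenyl] boronate complex of 8 | [Li+].C12(OCCO1)CC[C@@]3(C(=O)OC(C)(C)C)[C@@H]([B-]4(OC(C)(C)C(C)(C)O4)c4cc(C(F)(F)F)cc(C(F)(F)F)c4)CC[C@@H](C)[C@@H]23 | intermediate
10 | bromo ketal tert-butyl ester (Br cis to ester) | C12(OCCO1)CC[C@@]3(C(=O)OC(C)(C)C)[C@H](Br)CC[C@@H](C)[C@@H]23 | intermediate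
11 | (3aR,4R,7R,7aR)-4-bromo-7-methyl-1-oxooctahydro-3aH-indene-3a-carboxylic acid | O=C1CC[C@@]2(C(=O)O)[C@H](Br)CC[C@@H](C)[C@@H]12 | intermediate
12 | tricyclic bromo keto γ-lactone (rings A, B, C) | O=C1CC[C@@]23C(=O)O[C@@](C)(CC[C@H]2Br)[C@@H]13 | intermediate
13 | exocyclic methylene bromo lactone | C=C1CC[C@@]23C(=O)O[C@@](C)(CC[C@H]2Br)[C@@H]13 | intermediate
14 | B-alkyl-9-BBN adduct of 13 | C(B1C2CCCC1CCC2)[C@H]3CC[C@@]45C(=O)O[C@@](C)(CC[C@H]4Br)[C@@H]35 | intermediate
15 | primary iodide of the ring A–C fragment | IC[C@H]1CC[C@@]23C(=O)O[C@@](C)(CC[C@H]2Br)[C@@H]13 | intermediate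
16 | 6-methylhept-5-en-2-one | CC(=O)CCC=C(C)C | starting material
17 | 4-[(2S)-3,3-dimethyloxiran-2-yl]butan-2-one | CC(=O)CC[C@@H]1OC1(C)C | intermediate
18 | (5R)-5-bromo-6-hydroxy-6-methylheptan-2-one | CC(=O)CC[C@@H](Br)C(C)(C)O | intermediate
19 | (5R)-5-bromo-6-chloro-6-methylheptan-2-one | CC(=O)CC[C@@H](Br)C(C)(C)Cl | intermediate
20 | {[(5R)-5-bromo-6-chloro-6-methylhept-1-en-2-yl]oxy}trimethylsilane | C=C(O[Si](C)(C)C)CC[C@@H](Br)C(C)(C)Cl | intermediate
21 | (4R)-4-bromo-3,3-dimethylcyclohexan-1-one | O=C1CC[C@@H](Br)C(C)(C)C1 | intermediate
22 | alkylsamarium diiodide from 15 | I[Sm](I)C[C@H]1CC[C@@]23C(=O)O[C@@](C)(CC[C@H]2Br)[C@@H]13 | intermediate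
23 | tertiary alcohol (deacetyl target; ring D 1R,4R) | O[C@@]1(C[C@H]2CC[C@@]34C(=O)O[C@@](C)(CC[C@H]3Br)[C@@H]24)CC[C@@H](Br)C(C)(C)C1 | intermediate
24 | CNP0133010.1 | CC(=O)O[C@@]1(C[C@H]2CC[C@@]34C(=O)O[C@@](C)(CC[C@H]3Br)[C@@H]24)CC[C@@H](Br)C(C)(C)C1 | target

Total step count: 17. Longest linear sequence: 11 steps (1, 3 to 10, 16, 17, counted from acid 1).

**Steps most likely to fail**

Step 3. The cycloaddition may stall, because the boron-bearing diene terminus has to bond to a carbon that becomes quaternary. On long exposure the acidic catalyst may protodeboronate or oligomerise the diene. Any binding of the catalyst to the ester instead of the ketone would leak into the other regioisomer and erode face selectivity. The fallback separates bond construction from absolute control. It starts again from 2 and 5 and uses the uncatalysed thermal cycloaddition (toluene, 110 °C, sealed tube), the classical mode of reaction of 1-boryl dienes with doubly activated alkenes. This should give the endo adduct as a racemate, that is 6 together with the mirror-image adduct F1. Preparative chromatography on a chiral stationary phase then returns the route to 6.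

Step 6. The ate complex may form slowly at the neopentyl-type boron. The crowded complex may also react with NBS by single-electron transfer, so that a free radical is brominated with loss of stereospecificity. Bromination of the aryl ligand is a further leak. The fallback replaces electrophilic substitution at carbon by nucleophilic substitution. From 8, oxidation with NaBO3·4H2O (THF–H2O, rt) with retention should give the secondary alcohol F2. Appel bromination (CBr4, PPh3, CH2Cl2) with inversion then returns the route to 10.

Step 16. The alkyl radical or alkylsamarium may be quenched to a methyl group before it finds the hindered ketone. Electron transfer to the secondary bromides may compete. Bromine anchors the ring D chair only weakly, so reaction through the chair with axial bromine would cause poor facial selectivity at the carbinol carbon. The fallback joins the fragments by cross-coupling and installs the oxygen afterwards. Ketone 21 is converted by kinetic enolisation away from the gem-dimethyl group (LiN(SiMe3)2, PhNTf2, THF, −78 °C) into the enol triflate F3. The borane 14, generated from 13 as in step 10, is coupled with it in a B-alkyl Suzuki–Miyaura reaction (Pd(dppf)Cl2, Cs2CO3, DMF–THF–H2O) to give the trisubstituted ring D alkene F4. Mukaiyama hydration (Mn(dpm)3, PhSiH3, O2, i-PrOH) with Markovnikov selectivity then returns the route to 23, the carbinol epimers being separated at this stage.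

**Further compounds**
F1 | step 3 | mirror-image adduct (enantiomer of 6) | O=C1CC[C@]2(C(=O)OC(C)(C)C)[C@H](B3OC(C)(C)C(C)(C)O3)C=C[C@H](C)[C@H]12
F2 | step 6 | secondary alcohol (OH in place of boron in 8, same face) | C12(OCCO1)CC[C@@]3(C(=O)OC(C)(C)C)[C@@H](O)CC[C@@H](C)[C@@H]23
F3 | step 16 | (4R)-4-bromo-5,5-dimethylcyclohex-1-en-1-yl trifluoromethanesulfonate | FC(F)(F)S(=O)(=O)OC1=CC[C@@H](Br)C(C)(C)C1
F4 | step 16 | trisubstituted ring D alkene joined to the ring A–C fragment | C1(C[C@H]2CC[C@@]34C(=O)O[C@@](C)(CC[C@H]3Br)[C@@H]24)=CC[C@@H](Br)C(C)(C)C1
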